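Ring A is the guaiacyl ring and ring B the syringyl ring; C7 is the benzylic carbinol carbon, C8 the carbon carrying the ether oxygen to ring B, and C9 its hydroxymethyl carbon.
Retrosynthetic cuts, in order: the two O-benzyl bonds and the two ester oxidation levels (end game), C7–H (hydride onto a C7 aryl ketone), C8–O(ring B), C8–C9, and the glycerol C2–O bond to ring A.
Forward order: no ring is formed. The chain grows as glycerol ether on ring A (Mitsunobu), C8–C9 (Claisen methoxycarbonylation), C8–O to ring B (phenol alkylation by an alpha-bromo beta-keto ester), C7–H (transfer hydrogenation), then ester reduction and debenzylation.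
Enabling feature: C8 lies between the C7 aryl ketone on ring A and the C9 ester and carries the ring B oxygen, so the C8 hydrogen is doubly activated and C8 racemises freely, while the C7 aryl ketone is open to catalyst-controlled hydride transfer.
Stereochemistry: both centres come from one stereoconvergent reduction with dynamic kinetic resolution, C7 from the (S,S)-TsDPEN ruthenium catalyst and C8 from the syn preference of the reduction over rapidly equilibrating C8 epimers; the glycerol carbon is not stereogenic.

Key step: step 7

Assumption: the facial sense of the (S,S)-configured catalyst is taken from the simple aryl alkyl ketone model (S-configured 1-arylethanols from acetophenones), which corresponds to 7R here because C8 outranks the aryl carbon.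

Step 1
Reactants: 1 acetovanillone (4-hydroxy-3-methoxyacetophenone); 2 1,3-bis(benzyloxy)propan-2-ol
Product: 3 1-{4-[(1,3-bis(benzyloxy)propan-2-yl)oxy]-3-methoxyphenyl}ethan-1-one (ring A ketone carrying the dibenzyl glycerol 2-O-aryl ether)
Conditions: PPh3, DIAD, THF, 0 °C to rt
Reagents that add atoms: none
Why: Mitsunobu etherification, in which the phenol of 1 (acidified by the para acetyl group) is a good pronucleophile for the activated secondary carbinol of 2, whose two identical arms make the new ether carbon non-stereogenic, so that the inversion is of no consequence.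

Step 2
Reactants: 3 ring A ketone; 4 dimethyl carbonate
Product: 6 methyl 3-{4-[(1,3-bis(benzyloxy)propan-2-yl)oxy]-3-methoxyphenyl}-3-oxopropanoate (ring A beta-keto ester), via sodium enolate of the beta-keto ester 5 (not isolated)
Conditions: NaH (2.5 equiv), (MeO)2CO (excess), THF, reflux; then dilute aq HCl, 0 °C
Reagents that add atoms: none
Why: Crossed Claisen condensation of the methyl ketone enolate with the non-enolisable carbonate forms the C8–C9 bond, is driven by irreversible deprotonation of the product to enolate 5, and leaves the benzyl and aryl ethers untouched.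

Step 3
Reactants: 6 ring A beta-keto ester
Product: 7 racemic methyl 2-bromo-3-{4-[(1,3-bis(benzyloxy)propan-2-yl)oxy]-3-methoxyphenyl}-3-oxopropanoate
Conditions: NBS (1.0 equiv), NH4OAc (10 mol%), Et2O, rt
Reagents that add atoms: N-bromosuccinimide, O=C1CCC(=O)N1Br
Why: Electrophilic alpha-bromination of the enolisable beta-keto ester, whose C8 methylene reacts through its enol far faster than ring A (deactivated by the para acyl group), with one equivalent of NBS limiting dibromination and the racemic C8 centre being of no consequence.

Step 4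
Reactants: 8 sinapic acid ((E)-3-(4-hydroxy-3,5-dimethoxyphenyl)prop-2-enoic acid)
Product: 9 3-(4-hydroxy-3,5-dimethoxyphenyl)propanoic acid (dihydrosinapic acid)
Conditions: H2 (1 atm), 10% Pd/C, MeOH, rt
Reagents that add atoms: none
Why: Heterogeneous catalytic hydrogenation saturates the cinnamic C=C bond, while the arene, the phenol and the acid are inert at atmospheric pressure.

Step 5
Reactants: 9 dihydrosinapic acid
Product: 10 methyl 3-(4-hydroxy-3,5-dimethoxyphenyl)propanoate (methyl dihydrosinapate, ring B phenol)
Conditions: MeOH, H2SO4 (cat.), reflux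
Reagents that add atoms: methanol, CO
Why: Fischer esterification converts the acid into the methyl ester without alkylating the hindered phenol.

Step 6
Reactants: 7 racemic alpha-bromo beta-keto ester; 10 ring B phenol
Product: 11 racemic methyl 3-{4-[(1,3-bis(benzyloxy)propan-2-yl)oxy]-3-methoxyphenyl}-2-[2,6-dimethoxy-4-(3-methoxy-3-oxopropyl)phenoxy]-3-oxopropanoate (alpha-aryloxy beta-keto ester)
Conditions: K2CO3 (1.5 equiv), acetone, rt to 40 °C
Reagents that add atoms: none
Why: Williamson-type O-alkylation, in which the phenol of 10 deprotonated by K2CO3 displaces the bromide activated by two flanking carbonyl groups (SN2) and forms the C8–O bond to ring B, the configuration at C8 being irrelevant because it is equilibrated in step 7.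

Step 7
Reactants: 11 racemic alpha-aryloxy beta-keto ester
Product: 13 methyl (2S,3R)-3-{4-[(1,3-bis(benzyloxy)propan-2-yl)oxy]-3-methoxyphenyl}-2-[2,6-dimethoxy-4-(3-methoxy-3-oxopropyl)phenoxy]-3-hydroxypropanoate (syn hydroxy diester), via enol tautomer of the keto ester 12 (not isolated)
Conditions: RuCl[(S,S)-TsDPEN](p-cymene) (2 mol%), HCO2H/Et3N (5:2), CH2Cl2, 30 °C
Reagents that add atoms: none
Why: The divalent ruthenium chloride precatalyst is converted by formate into a ruthenium hydride that passes hydride from the metal and a proton from the ligand NH2 to the C7 carbonyl in a concerted outer-sphere six-membered transition state, with the ring A aryl group held against the p-cymene ligand by a CH–pi contact so that a single ketone face is reduced. The closest known reaction type is the Noyori–Ikariya asymmetric transfer hydrogenation of alpha-alkoxy beta-keto esters under dynamic kinetic resolution, which delivers syn alpha-alkoxy beta-hydroxy esters; no ring is closed. C7 is controlled by the (S,S)-TsDPEN ligand (aryl ketone model, 3R in the ester and 7R in the target), and C8 by the substrate: as no metal chelate can form in an outer-sphere transfer, the C8 epimer that places the aryloxy group anti to the incoming hydride with the small C8 hydrogen next to ring A (polar Felkin–Anh arrangement) is reduced faster, which gives the syn (2S,3R) isomer. The step needs ketone-over-ester chemoselectivity, face selectivity at C7 and syn diastereoselection coupled to fast racemisation; the first is inherent to this catalyst class, and the last is secured by the C8 hydrogen lying between ketone and ester, so that the epimers should interconvert through enol 12 in the HCO2H/Et3N medium faster than either is reduced. Once C7 is a carbinol the C8 hydrogen is activated by the ester alone, so the product should be configurationally stable under the conditions.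

Step 8
Reactants: 13 syn-(2S,3R) hydroxy diester
Product: 14 (1R,2R)-1-{4-[(1,3-bis(benzyloxy)propan-2-yl)oxy]-3-methoxyphenyl}-2-[4-(3-hydroxypropyl)-2,6-dimethoxyphenoxy]propane-1,3-diol (threo triol with benzylated glycerol arms)
Conditions: LiAlH4 (excess), THF, 0 °C to rt; Fieser work-up (H2O, aq NaOH)
Reagents that add atoms: none
Why: Hydride reduction of both methyl esters to the C9 and side-chain primary alcohols is fast at 0 °C, proceeds through aluminium alkoxides that are not prone to retro-aldol cleavage or C8 epimerisation, and leaves the benzyl and aryl ethers and both stereocentres untouched.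

Step 9
Reactants: 14 benzylated threo triol
Product: 15 (1R,2R)-1-{4-[(1,3-dihydroxypropan-2-yl)oxy]-3-methoxyphenyl}-2-[4-(3-hydroxypropyl)-2,6-dimethoxyphenoxy]propane-1,3-diol (CNP0324330.2)
Conditions: H2 (1 atm), 10% Pd/C, EtOAc/EtOH, rt
Reagents that add atoms: none
Why: Catalytic hydrogenolysis cleaves the two primary alkyl benzyl ethers under neutral conditions, under which the free C7 hydroxyl (not acylated, and deactivated towards C–O cleavage by the adjacent C8 aryloxy group) and the aryl ethers should be retained and C7 and C8 are not touched.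

Compound list
1 | acetovanillone (4-hydroxy-3-methoxyacetophenone) | CC(=O)c1ccc(O)c(OC)c1 | starting material
2 | 1,3-bis(benzyloxy)propan-2-ol | OC(COCc1ccccc1)COCc1ccccc1 | starting material
3 | 1-{4-[(1,3-bis(benzyloxy)propan-2-yl)oxy]-3-methoxyphenyl}ethan-1-one | CC(=O)c1ccc(OC(COCc2ccccc2)COCc2ccccc2)c(OC)c1 | intermediate
4 | dimethyl carbonate | COC(=O)OC | starting material
5 | sodium (Z)-enolate of methyl 3-{4-[(1,3-bis(benzyloxy)propan-2-yl)oxy]-3-methoxyphenyl}-3-oxopropanoate | [Na+].COC(=O)/C=C(\[O-])c1ccc(OC(COCc2ccccc2)COCc2ccccc2)c(OC)c1 | intermediate (not isolated)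
6 | methyl 3-{4-[(1,3-bis(benzyloxy)propan-2-yl)oxy]-3-methoxyphenyl}-3-oxopropanoate | COC(=O)CC(=O)c1ccc(OC(COCc2ccccc2)COCc2ccccc2)c(OC)c1 | intermediate
7 | racemic methyl 2-bromo-3-{4-[(1,3-bis(benzyloxy)propan-2-yl)oxy]-3-methoxyphenyl}-3-oxopropanoate | COC(=O)C(Br)C(=O)c1ccc(OC(COCc2ccccc2)COCc2ccccc2)c(OC)c1 | intermediate
8 | sinapic acid | OC(=O)/C=C/c1cc(OC)c(O)c(OC)c1 | starting material
9 | 3-(4-hydroxy-3,5-dimethoxyphenyl)propanoic acid | OC(=O)CCc1cc(OC)c(O)c(OC)c1 | intermediate
10 | methyl 3-(4-hydroxy-3,5-dimethoxyphenyl)propanoate | COC(=O)CCc1cc(OC)c(O)c(OC)c1 | intermediate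
11 | racemic methyl 3-{4-[(1,3-bis(benzyloxy)propan-2-yl)oxy]-3-methoxyphenyl}-2-[2,6-dimethoxy-4-(3-methoxy-3-oxopropyl)phenoxy]-3-oxopropanoate | COc1cc(C(=O)C(C(=O)OC)Oc2c(OC)cc(CCC(=O)OC)cc2OC)ccc1OC(COCc3ccccc3)COCc3ccccc3 | intermediate
12 | enol tautomer of 11 (hydroxyl hydrogen-bonded to the ester carbonyl) | COc1cc(/C(O)=C(/C(=O)OC)Oc2c(OC)cc(CCC(=O)OC)cc2OC)ccc1OC(COCc3ccccc3)COCc3ccccc3 | intermediate (not isolated)
13 | methyl (2S,3R)-3-{4-[(1,3-bis(benzyloxy)propan-2-yl)oxy]-3-methoxyphenyl}-2-[2,6-dimethoxy-4-(3-methoxy-3-oxopropyl)phenoxy]-3-hydroxypropanoate | COc1cc([C@@H](O)[C@@H](C(=O)OC)Oc2c(OC)cc(CCC(=O)OC)cc2OC)ccc1OC(COCc3ccccc3)COCc3ccccc3 | intermediate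
14 | (1R,2R)-1-{4-[(1,3-bis(benzyloxy)propan-2-yl)oxy]-3-methoxyphenyl}-2-[4-(3-hydroxypropyl)-2,6-dimethoxyphenoxy]propane-1,3-diol | COc1cc([C@@H](O)[C@@H](CO)Oc2c(OC)cc(CCCO)cc2OC)ccc1OC(COCc3ccccc3)COCc3ccccc3 | intermediate
15 | (1R,2R)-1-{4-[(1,3-dihydroxypropan-2-yl)oxy]-3-methoxyphenyl}-2-[4-(3-hydroxypropyl)-2,6-dimethoxyphenoxy]propane-1,3-diol (CNP0324330.2) | COc1cc([C@@H](O)[C@@H](CO)Oc2c(OC)cc(CCCO)cc2OC)ccc1OC(CO)CO | target

Total step count: 9 steps.
Longest linear sequence: 7 steps (steps 1, 2, 3, 6, 7, 8 and 9, from acetovanillone 1); the ring B phenol 10 is made in 2 steps (steps 4 and 5) and joined in step 6.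

Steps most likely to fail

Step 7 (key step). The C8 epimers may interconvert too slowly relative to hydride transfer, or the Felkin preference may be small, so that the anti (erythro) isomer accompanies the product. The electron-rich, hindered ketone may also be reduced slowly or with a facial sense opposite to the model, in which case the mirror-image ligand would be tried first. The fallback sets out from 2 and 10 and returns at 14; it replaces the reduction by an auxiliary-controlled syn-aldol that forms the C7–C8 bond. Commercial vanillin is etherified with 2 under the Mitsunobu conditions of step 1 to give 4-[(1,3-bis(benzyloxy)propan-2-yl)oxy]-3-methoxybenzaldehyde F1. (S)-4-Benzyloxazolidin-2-one is N-acylated (n-BuLi, bromoacetyl bromide, THF, −78 °C) to (S)-4-benzyl-3-(bromoacetyl)oxazolidin-2-one F2, which alkylates phenol 10 (K2CO3, acetone) to give the N-(aryloxyacetyl)oxazolidinone F3. Its boron enolate (Bu2BOTf, iPr2NEt, CH2Cl2, −78 °C) should add to F1 through a chair Zimmerman–Traxler transition state to give the Evans syn-aldol adduct F4 with the (2S,3R) configuration in the acyl chain. LiBH4 in THF/MeOH then removes the auxiliary reductively and reduces the side-chain methyl ester in the same operation, giving 14.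

Step 6. The hindered, electron-rich phenoxide may attack bromine instead of carbon, which returns 6 by reductive debromination and consumes the phenol by oxidation or ring bromination. C-alkylation or a second alkylation of the acidic product may also compete. The fallback sets out from 6 and returns at 11. Regitz diazo transfer to 6 (4-acetamidobenzenesulfonyl azide, Et3N, MeCN) gives the alpha-diazo beta-keto ester F5. Dirhodium tetraacetate, Rh2(OAc)4 (1 mol%), in CH2Cl2 in the presence of phenol 10 then effects carbenoid O–H insertion, forming the same C8–O bond under neutral, non-basic conditions with loss of N2.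

Step 9. Hydrogenolysis may not stop at the benzyl ethers: the electron-rich benzylic C7–O bond may also be cleaved, or the primary alkyl benzyl ethers may react so sluggishly that harsher conditions are forced. The fallback sets out from 11 and returns at 15; it removes the benzyl groups before the benzylic carbinol exists. Hydrogenolysis of 11 (H2, Pd/C, EtOAc, rt), where C7 is still a ketone, gives the diol keto ester F6. The transfer hydrogenation of step 7 is then run on F6, the free hydroxyl groups being tolerated by the catalyst, to give the syn hydroxy diester diol F7. LiAlH4 reduction of its two esters delivers 15 directly.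

Further compounds
F1 | step 7 | 4-[(1,3-bis(benzyloxy)propan-2-yl)oxy]-3-methoxybenzaldehyde | O=Cc1ccc(OC(COCc2ccccc2)COCc2ccccc2)c(OC)c1
F2 | step 7 | (S)-4-benzyl-3-(bromoacetyl)oxazolidin-2-one | O=C(CBr)N1C(=O)OC[C@@H]1Cc2ccccc2
F3 | step 7 | methyl 3-[4-(2-{(S)-4-benzyl-2-oxooxazolidin-3-yl}-2-oxoethoxy)-3,5-dimethoxyphenyl]propanoate | COC(=O)CCc1cc(OC)c(OCC(=O)N2C(=O)OC[C@@H]2Cc3ccccc3)c(OC)c1
F4 | step 7 | (S)-4-benzyl-3-[(2S,3R)-3-{4-[(1,3-bis(benzyloxy)propan-2-yl)oxy]-3-methoxyphenyl}-2-[2,6-dimethoxy-4-(3-methoxy-3-oxopropyl)phenoxy]-3-hydroxypropanoyl]oxazolidin-2-one | COc1cc([C@@H](O)[C@@H](C(=O)N4C(=O)OC[C@@H]4Cc5ccccc5)Oc2c(OC)cc(CCC(=O)OC)cc2OC)ccc1OC(COCc3ccccc3)COCc3ccccc3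
F5 | step 6 | methyl 2-diazo-3-{4-[(1,3-bis(benzyloxy)propan-2-yl)oxy]-3-methoxyphenyl}-3-oxopropanoate | COC(=O)C(=[N+]=[N-])C(=O)c1ccc(OC(COCc2ccccc2)COCc2ccccc2)c(OC)c1
F6 | step 9 | racemic methyl 3-{4-[(1,3-dihydroxypropan-2-yl)oxy]-3-methoxyphenyl}-2-[2,6-dimethoxy-4-(3-methoxy-3-oxopropyl)phenoxy]-3-oxopropanoate | COc1cc(C(=O)C(C(=O)OC)Oc2c(OC)cc(CCC(=O)OC)cc2OC)ccc1OC(CO)CO
F7 | step 9 | methyl (2S,3R)-3-{4-[(1,3-dihydroxypropan-2-yl)oxy]-3-methoxyphenyl}-2-[2,6-dimethoxy-4-(3-methoxy-3-oxopropyl)phenoxy]-3-hydroxypropanoate | COc1cc([C@@H](O)[C@@H](C(=O)OC)Oc2c(OC)cc(CCC(=O)OC)cc2OC)ccc1OC(CO)CO
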